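**Strategy.** The route rests on disconnecting ring A of the apigenin unit (C4a'', C5''–C8'', C8a'') back to a 4‑pyranone that already carries ring C and the diaryl ether. The feature exploited is the meta pair of oxygens on C5'' and C7'' of that ring, fused along C4a''–C8a'': a pyranonylketene delivers C8'' and C5''–O, a siloxyalkyne C6'' and C7''–O. In one operation, Wolff rearrangement of diazo ketone 15, (2+2) addition of alkyne 22, 4π opening and 6π closure onto pyranone C5 should form four C–C bonds and ring A. Precursor 15 is the benzyl‑protected acacetin 8‑aryl ether whose aryl ring carries a 6‑diazoacetyl‑4‑pyranone.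

Key step: step 12

Remark: pyranone locants follow the name of 15 (O1, aryl on C2, diazoacetyl on C6), so the carbon that becomes C4a'' is pyranone C5; 1 is taken as a catalogue chemical, whereas alkyne 22 is not and is made in steps 9 to 11.

**Step 1**
Reactants: 1 acetophenone 1-[2,4-bis(benzyloxy)-6-hydroxyphenyl]ethanone; 2 p-anisaldehyde (4-methoxybenzaldehyde)
Product: 3 chalcone (E)-1-[2,4-bis(benzyloxy)-6-hydroxyphenyl]-3-(4-methoxyphenyl)prop-2-en-1-one
Conditions: KOH (50% aq.), EtOH, rt
Reagents that add atoms: none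
Why: Claisen–Schmidt condensation of the acetophenone enolate with a non-enolizable aldehyde should give the chalcone, whose E alkene is set thermodynamically by dehydration to the conjugated enone.

**Step 2**
Reactants: 3 chalcone
Product: 4 flavone 5,7-bis(benzyloxy)-2-(4-methoxyphenyl)-4H-chromen-4-one
Conditions: I2 (10 mol %), DMSO, 120 °C
Reagents that add atoms: none
Why: Oxidative cyclization of a 2'-hydroxychalcone (oxa-Michael closure, then iodine-mediated dehydrogenation with DMSO as terminal oxidant) is a standard flavone synthesis that benzyl ethers should survive.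

**Step 3**
Reactants: 4 flavone
Product: 5 iodoflavone 5,7-bis(benzyloxy)-8-iodo-2-(4-methoxyphenyl)-4H-chromen-4-one
Conditions: N-iodosuccinimide (1.1 equiv), CF3CO2H (0.2 equiv), MeCN–CH2Cl2, 0 °C to rt, dark
Reagents that add atoms: N-iodosuccinimide, O=C1CCC(=O)N1I
Why: Electrophilic aromatic iodination should occur at C8, which is activated by O1 and the 7-benzyloxy group (ortho) and the 5-benzyloxy group (para) and is less hindered than C6 between two benzyloxy groups.

**Step 4**
Reactants: 5 iodoflavone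
Product: 7 hydroxyflavone 5,7-bis(benzyloxy)-8-hydroxy-2-(4-methoxyphenyl)-4H-chromen-4-one, via 8-pinacolboronate 6 (not isolated)
Conditions: PdCl2(MeCN)2 (3 mol %), SPhos, pinacolborane, Et3N, 1,4-dioxane, 80 °C; then aq. NaOH, 30% H2O2, THF, 0 °C
Reagents that add atoms: pinacolborane, [H]B1OC(C)(C)C(C)(C)O1 (boryl group of 6 only); hydrogen peroxide, OO (hydroxyl oxygen of 7)
Why: Miyaura–Masuda borylation on zerovalent palladium with a bulky biarylphosphine is suited to electron-rich, doubly ortho-substituted aryl iodides, and ipso oxidation of the boronate in the same flask should give the C8 phenol without positional change.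

**Step 5**
Reactants: 7 hydroxyflavone; 8 4'-fluoroacetophenone (1-(4-fluorophenyl)ethanone)
Product: 9 ketone 8-(4-acetylphenoxy)-5,7-bis(benzyloxy)-2-(4-methoxyphenyl)-4H-chromen-4-one
Conditions: K2CO3, DMAc, 120 °C
Reagents that add atoms: none
Why: Nucleophilic aromatic substitution should proceed because the para-acetyl group stabilizes the Meisenheimer adduct and fluoride is the best leaving group, while the fully etherified flavone is inert to carbonate.

**Step 6**
Reactants: 9 ketone
Product: 10 diketone 1-(4-{[5,7-bis(benzyloxy)-2-(4-methoxyphenyl)-4-oxo-4H-chromen-8-yl]oxy}phenyl)butane-1,3-dione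
Conditions: NaH (3 equiv), EtOAc (6 equiv), THF, 60 °C; aq. HCl
Reagents that add atoms: ethyl acetate, CCOC(C)=O
Why: Crossed Claisen condensation of the only enolizable ketone with ethyl acetate is driven by formation of the stabilized β-diketone enolate, and no other site in 9 carries an acidic hydrogen.

**Step 7**
Reactants: 10 diketone; 11 di-tert-butyl oxalate
Product: 13 acid 6-(4-{[5,7-bis(benzyloxy)-2-(4-methoxyphenyl)-4-oxo-4H-chromen-8-yl]oxy}phenyl)-4-oxo-4H-pyran-2-carboxylic acid, via triketo tert-butyl ester 12 (not isolated)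
Conditions: KOtBu (2.5 equiv), THF, 0 °C to rt; aq. HCl; then CF3CO2H–CH2Cl2 (1:4), rt
Reagents that add atoms: none
Why: Claisen condensation under equilibrating conditions should acylate the terminal methyl group because only that adduct gives a doubly stabilized dienolate, and acid then effects cyclodehydration of the 1,3,5-tricarbonyl chain to the 4-pyranone together with tert-butyl ester cleavage, so that no basic hydrolysis of a pyranone ester is needed.

**Step 8**
Reactants: 13 acid
Product: 15 diazo ketone 8-{4-[6-(2-diazoacetyl)-4-oxo-4H-pyran-2-yl]phenoxy}-5,7-bis(benzyloxy)-2-(4-methoxyphenyl)-4H-chromen-4-one, via isobutyl carbonic anhydride 14 (not isolated)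
Conditions: iBuOCOCl, N-methylmorpholine, THF, −15 °C; then Me3SiCHN2, MeCN, 0 °C to rt; aq. NaHCO3
Reagents that add atoms: (trimethylsilyl)diazomethane, C[Si](C)(C)C=[N+]=[N-]; isobutyl chloroformate, CC(C)COC(Cl)=O (carbonate part of 14 only)
Why: Arndt–Eistert-type acylation of a diazoalkane should occur at the more electrophilic pyranoyl carbonyl of the mixed anhydride, with the silyl group lost to the carbonate or on work-up, and avoiding an acid chloride keeps the two pyranone-type carbonyls from being turned into chloropyrylium salts.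

**Step 9**
Reactants: 16 tetrahydrofuran; 17 chlorotriisopropylsilane
Product: 19 triisopropyl(vinyloxy)silane, via lithium ethenolate 18 (not isolated)
Conditions: n-BuLi, THF (reactant and solvent), rt, 16 h; then 17, DMPU, 0 °C to rt
Reagents that add atoms: none
Why: α-Lithiation of tetrahydrofuran followed by (3+2) cycloreversion is the established source of the lithium enolate of acetaldehyde, and a silyl chloride in a dipolar cosolvent should silylate it on oxygen (enolate O-silylation).

**Step 10**
Reactants: 19 triisopropyl(vinyloxy)silane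
Product: 21 [(2-bromoethenyl)oxy]triisopropylsilane (E/Z mixture), via 1,2-dibromoethyl silyl ether 20 (not isolated)
Conditions: Br2, CH2Cl2, −78 °C; then Et3N, −78 °C to rt
Reagents that add atoms: bromine, BrBr
Why: Bromination–dehydrobromination of an enol ether (bromine addition, then amine-induced loss of HBr from the α-bromo ether through its oxocarbenium ion) is the classical route to 2-bromovinyl ethers, and the bulky silyl group should resist bromide attack at silicon.

**Step 11**
Reactants: 21 [(2-bromoethenyl)oxy]triisopropylsilane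
Product: 22 (ethynyloxy)triisopropylsilane [(triisopropylsilyloxy)acetylene]
Conditions: LiN(iPr)2 (2.2 equiv), THF, −78 °C; aq. NH4Cl, −78 °C
Reagents that add atoms: none
Why: Base-induced β-elimination of HBr from a 2-halovinyl ether is the textbook ynol ether synthesis, and because the O–Si bond is already in place no competition between O- and C-silylation can arise.

**Step 12**
Reactants: 15 diazo ketone; 22 (ethynyloxy)triisopropylsilane
Product: 26 silyl ether 5,7-bis(benzyloxy)-8-{4-[5-hydroxy-4-oxo-7-(triisopropylsilyloxy)-4H-chromen-2-yl]phenoxy}-2-(4-methoxyphenyl)-4H-chromen-4-one, via pyranonylketene 23 (not isolated), via siloxycyclobutenone 24 (not isolated), via dienylketene 25 (not isolated)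
Conditions: 22 (3 equiv), ClCH2CH2Cl (degassed, dilute), 420 nm LEDs, rt, until N2 evolution ends; then 80 °C
Reagents that add atoms: none
Why: Proposed new method: irradiation into the weak visible band of the diazo ketone, where neither the flavone nor the pyranone absorbs, should expel N2 and trigger a Wolff shift of the pyranonyl group to ketene 23, whose carbonyl carbon is attacked by the unsubstituted carbon of the polarized siloxyalkyne in a (2+2) cycloaddition to cyclobutenone 24; heating should then open 24 by 4π electrocyclic cleavage to dienylketene 25, which closes by 6π electrocyclization onto pyranone C5 and tautomerizes to the chelated phenol. The closest known reaction type is the photochemical Danheiser benzannulation of aryl and heteroaryl α-diazo ketones with siloxyalkynes, which has not been shown on a 4-pyranone whose C5=C6 bond is part of a cross-conjugated vinylogous ester. Ring A is closed by a thermal six-electron disrotatory electrocyclization (C4a''–C5''), after the Wolff shift has made C8a''–C8'' and the (2+2) step C5''–C6'' and C7''–C8''. No stereocentre is formed, and the racemic centre of 24 disappears on aromatization. Regioselectivity is needed twice: ynol ether polarization places the silyloxy carbon next to the ketene α-carbon and hence at C7'', meta to the new C5'' hydroxyl, and the closure has a single option because C6 is flanked on its other side by O1. Chemoselectivity rests on the absence of free hydroxyl groups in 15, so that the ketene meets only the alkyne, and on the hydrogen bond from the new 5''-OH to C4''=O, which should protect the product from acylation by further ketene.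

**Step 13**
Reactants: 26 silyl ether
Product: 28 target 8-[4-(5,7-dihydroxy-4-oxo-4H-chromen-2-yl)phenoxy]-5,7-dihydroxy-2-(4-methoxyphenyl)-4H-chromen-4-one, via 5'',7''-diol dibenzyl ether 27 (not isolated)
Conditions: Bu4NF, AcOH, THF, 0 °C; then MeOH, 10% Pd/C, H2 (1 atm), rt
Reagents that add atoms: none
Why: Fluoride-induced desilylation of the aryl silyl ether (the stabilized 7''-phenoxide is a good leaving group) and hydrogenolysis of the two benzyl ethers over Pd/C in the same flask should leave the flavone C2=C3 bonds, the diaryl ether and the methyl ether untouched.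

**Compound list**

1 | 1-[2,4-bis(benzyloxy)-6-hydroxyphenyl]ethanone | CC(=O)c1c(O)cc(OCc2ccccc2)cc1OCc1ccccc1 | starting material
2 | 4-methoxybenzaldehyde | COc1ccc(C=O)cc1 | starting material
3 | (E)-1-[2,4-bis(benzyloxy)-6-hydroxyphenyl]-3-(4-methoxyphenyl)prop-2-en-1-one | COc1ccc(/C=C/C(=O)c2c(O)cc(OCc3ccccc3)cc2OCc2ccccc2)cc1 | intermediate
4 | 5,7-bis(benzyloxy)-2-(4-methoxyphenyl)-4H-chromen-4-one | COc1ccc(-c2cc(=O)c3c(OCc4ccccc4)cc(OCc4ccccc4)cc3o2)cc1 | intermediate
5 | 5,7-bis(benzyloxy)-8-iodo-2-(4-methoxyphenyl)-4H-chromen-4-one | COc1ccc(-c2cc(=O)c3c(OCc4ccccc4)cc(OCc4ccccc4)c(I)c3o2)cc1 | intermediate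
6 | 5,7-bis(benzyloxy)-2-(4-methoxyphenyl)-8-(4,4,5,5-tetramethyl-1,3,2-dioxaborolan-2-yl)-4H-chromen-4-one | COc1ccc(-c2cc(=O)c3c(OCc4ccccc4)cc(OCc4ccccc4)c(B4OC(C)(C)C(C)(C)O4)c3o2)cc1 | intermediate
7 | 5,7-bis(benzyloxy)-8-hydroxy-2-(4-methoxyphenyl)-4H-chromen-4-one | COc1ccc(-c2cc(=O)c3c(OCc4ccccc4)cc(OCc4ccccc4)c(O)c3o2)cc1 | intermediate
8 | 1-(4-fluorophenyl)ethanone | CC(=O)c1ccc(F)cc1 | starting material
9 | 8-(4-acetylphenoxy)-5,7-bis(benzyloxy)-2-(4-methoxyphenyl)-4H-chromen-4-one | COc1ccc(-c2cc(=O)c3c(OCc4ccccc4)cc(OCc4ccccc4)c(Oc4ccc(C(C)=O)cc4)c3o2)cc1 | intermediate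
10 | 1-(4-{[5,7-bis(benzyloxy)-2-(4-methoxyphenyl)-4-oxo-4H-chromen-8-yl]oxy}phenyl)butane-1,3-dione | COc1ccc(-c2cc(=O)c3c(OCc4ccccc4)cc(OCc4ccccc4)c(Oc4ccc(C(=O)CC(C)=O)cc4)c3o2)cc1 | intermediate
11 | di-tert-butyl oxalate | CC(C)(C)OC(=O)C(=O)OC(C)(C)C | starting material
12 | tert-butyl 6-(4-{[5,7-bis(benzyloxy)-2-(4-methoxyphenyl)-4-oxo-4H-chromen-8-yl]oxy}phenyl)-2,4,6-trioxohexanoate | COc1ccc(-c2cc(=O)c3c(OCc4ccccc4)cc(OCc4ccccc4)c(Oc4ccc(C(=O)CC(=O)CC(=O)C(=O)OC(C)(C)C)cc4)c3o2)cc1 | intermediate
13 | 6-(4-{[5,7-bis(benzyloxy)-2-(4-methoxyphenyl)-4-oxo-4H-chromen-8-yl]oxy}phenyl)-4-oxo-4H-pyran-2-carboxylic acid | COc1ccc(-c2cc(=O)c3c(OCc4ccccc4)cc(OCc4ccccc4)c(Oc4ccc(-c5cc(=O)cc(C(=O)O)o5)cc4)c3o2)cc1 | intermediate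
14 | mixed anhydride of acid 13 with isobutyl hydrogen carbonate | COc1ccc(-c2cc(=O)c3c(OCc4ccccc4)cc(OCc4ccccc4)c(Oc4ccc(-c5cc(=O)cc(C(=O)OC(=O)OCC(C)C)o5)cc4)c3o2)cc1 | intermediate
15 | 8-{4-[6-(2-diazoacetyl)-4-oxo-4H-pyran-2-yl]phenoxy}-5,7-bis(benzyloxy)-2-(4-methoxyphenyl)-4H-chromen-4-one | COc1ccc(-c2cc(=O)c3c(OCc4ccccc4)cc(OCc4ccccc4)c(Oc4ccc(-c5cc(=O)cc(C(=O)C=[N+]=[N-])o5)cc4)c3o2)cc1 | intermediate
16 | tetrahydrofuran | C1CCOC1 | starting material
17 | chlorotriisopropylsilane | CC(C)[Si](Cl)(C(C)C)C(C)C | starting material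
18 | lithium ethenolate (lithium enolate of acetaldehyde) | [Li]OC=C | intermediate
19 | triisopropyl(vinyloxy)silane | C=CO[Si](C(C)C)(C(C)C)C(C)C | intermediate
20 | (1,2-dibromoethoxy)triisopropylsilane (racemic) | BrCC(Br)O[Si](C(C)C)(C(C)C)C(C)C | intermediate
21 | [(2-bromoethenyl)oxy]triisopropylsilane (E/Z mixture) | BrC=CO[Si](C(C)C)(C(C)C)C(C)C | intermediate
22 | (ethynyloxy)triisopropylsilane | C#CO[Si](C(C)C)(C(C)C)C(C)C | intermediate
23 | ketene of 15 after Wolff shift: 8-{4-[4-oxo-6-(2-oxoethenyl)-4H-pyran-2-yl]phenoxy}-5,7-bis(benzyloxy)-2-(4-methoxyphenyl)-4H-chromen-4-one | COc1ccc(-c2cc(=O)c3c(OCc4ccccc4)cc(OCc4ccccc4)c(Oc4ccc(-c5cc(=O)cc(C=C=O)o5)cc4)c3o2)cc1 | intermediate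
24 | cyclobutenone: 4-(pyranon-6-yl)-3-(triisopropylsilyloxy)cyclobut-2-en-1-one carried on the same aryl ether (racemic at the ring CH) | COc1ccc(-c2cc(=O)c3c(OCc4ccccc4)cc(OCc4ccccc4)c(Oc4ccc(-c5cc(=O)cc(C6C(=O)C=C6O[Si](C(C)C)(C(C)C)C(C)C)o5)cc4)c3o2)cc1 | intermediate
25 | dienylketene: 4-(pyranon-6-yl)-3-(triisopropylsilyloxy)buta-1,3-dien-1-one carried on the same aryl ether, ketenyl carbon cis to the pyranonyl group | COc1ccc(-c2cc(=O)c3c(OCc4ccccc4)cc(OCc4ccccc4)c(Oc4ccc(-c5cc(=O)cc(/C=C(O[Si](C(C)C)(C(C)C)C(C)C)\C=C=O)o5)cc4)c3o2)cc1 | intermediate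
26 | 5,7-bis(benzyloxy)-8-{4-[5-hydroxy-4-oxo-7-(triisopropylsilyloxy)-4H-chromen-2-yl]phenoxy}-2-(4-methoxyphenyl)-4H-chromen-4-one | COc1ccc(-c2cc(=O)c3c(OCc4ccccc4)cc(OCc4ccccc4)c(Oc4ccc(-c5cc(=O)c6c(O)cc(O[Si](C(C)C)(C(C)C)C(C)C)cc6o5)cc4)c3o2)cc1 | intermediate
27 | 5,7-bis(benzyloxy)-8-[4-(5,7-dihydroxy-4-oxo-4H-chromen-2-yl)phenoxy]-2-(4-methoxyphenyl)-4H-chromen-4-one | COc1ccc(-c2cc(=O)c3c(OCc4ccccc4)cc(OCc4ccccc4)c(Oc4ccc(-c5cc(=O)c6c(O)cc(O)cc6o5)cc4)c3o2)cc1 | intermediate
28 | 8-[4-(5,7-dihydroxy-4-oxo-4H-chromen-2-yl)phenoxy]-5,7-dihydroxy-2-(4-methoxyphenyl)-4H-chromen-4-one (CNP0295851.0) | COc1ccc(-c2cc(=O)c3c(O)cc(O)c(Oc4ccc(-c5cc(=O)c6c(O)cc(O)cc6o5)cc4)c3o2)cc1 | target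

**Totals.** Total step count: 13. Longest linear sequence: 10 steps (steps 1 to 8, 12 and 13); the alkyne branch (steps 9 to 11) joins at step 12.

**Steps most likely to fail**

Step 12 (Proposed new method). The ketene may be lost to dimerization or to traces of nucleophiles before the alkyne captures it. The 6π closure onto the electron-poor pyranone C5 may also be slow enough for the cyclobutenone and dienylketene to decompose on heating. The fallback uses known chemistry, sets out from 7 and comes back at 28. Nucleophilic aromatic substitution of 7 on 4-fluorobenzaldehyde (K2CO3, DMAc, 100 °C) should give 4-{[5,7-bis(benzyloxy)-2-(4-methoxyphenyl)-4-oxo-4H-chromen-8-yl]oxy}benzaldehyde F1. Claisen–Schmidt condensation of this aldehyde with a second portion of 1 (KOH, EtOH, rt) should give the 2'-hydroxychalcone F2. Oxidative cyclization (catalytic I2, DMSO, 120 °C) should then give the tetra-O-benzyl biflavone F3, and hydrogenolysis (H2, 10% Pd/C, THF–MeOH) should deliver 28.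

Step 10. Bromide may attack silicon in the bromonium or oxocarbenium stage, which would cleave the silyl group and release bromoacetaldehyde, and the α-bromo silyl ether may hydrolyse before elimination. The fallback sets out from 17 and comes back at 22, replacing steps 9 to 11. LiC≡CH (acetylene, n-BuLi, THF, −78 °C) would be oxidized with LiOOtBu (from tBuOOH and LiN(SiMe3)2) to lithium ethynolate F4, which the bulky chlorosilane 17 should silylate on oxygen at −78 to 0 °C to give 22 directly.

Step 4. Protodeiodination of the hindered arylpalladium intermediate by the borane may outrun borylation, and alkaline peroxide may begin to degrade the flavone during the oxidation. The fallback sets out from 5 and comes back at 9. An Ullmann-type C–O coupling of 5 with 4'-hydroxyacetophenone (CuI, picolinic acid, K3PO4, DMSO, 90 °C) would form the diaryl ether from the iodide itself and so bypass 6, 7 and step 5; it makes no new compound.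

**Further compounds**

F1 | step 12 | 4-{[5,7-bis(benzyloxy)-2-(4-methoxyphenyl)-4-oxo-4H-chromen-8-yl]oxy}benzaldehyde | COc1ccc(-c2cc(=O)c3c(OCc4ccccc4)cc(OCc4ccccc4)c(Oc4ccc(C=O)cc4)c3o2)cc1
F2 | step 12 | (E)-1-[2,4-bis(benzyloxy)-6-hydroxyphenyl]-3-(4-{[5,7-bis(benzyloxy)-2-(4-methoxyphenyl)-4-oxo-4H-chromen-8-yl]oxy}phenyl)prop-2-en-1-one | COc1ccc(-c2cc(=O)c3c(OCc4ccccc4)cc(OCc4ccccc4)c(Oc4ccc(/C=C/C(=O)c5c(O)cc(OCc6ccccc6)cc5OCc5ccccc5)cc4)c3o2)cc1
F3 | step 12 | 5,7-bis(benzyloxy)-8-{4-[5,7-bis(benzyloxy)-4-oxo-4H-chromen-2-yl]phenoxy}-2-(4-methoxyphenyl)-4H-chromen-4-one | COc1ccc(-c2cc(=O)c3c(OCc4ccccc4)cc(OCc4ccccc4)c(Oc4ccc(-c5cc(=O)c6c(OCc7ccccc7)cc(OCc7ccccc7)cc6o5)cc4)c3o2)cc1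
F4 | step 10 | lithium ethynolate | [Li]OC#C
F0 | step 4 | none | none
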